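## Structural features

The target is a 2-aryl-3-(hydroxymethyl)-2,3-dihydrobenzofuran. Ring A is the benzene ring fused to the dihydrofuran (O1, C2, C3, C3a, C7a); it carries a methoxy group at C7 and a 2-(methoxycarbonyl)ethyl chain at C5. Ring B, a 4-hydroxy-3,5-dimethoxyphenyl group, sits on C2, and the hydroxymethyl carbon (called C9 here) sits on C3. The only stereocentres are the neighbours C2 (S) and C3 (R), trans to each other across the five-membered ring. The C2–O1 bond is the weak point: it is benzylic and an aryl ether at once, and it lies para to the free phenol of ring B. It can therefore ionise to a quinone methide under acid or hot base, be cut by hydrogenolysis, or be dehydrogenated to the benzofuran. The methyl ester rules out hydrides and hard nucleophiles, and the free phenol is easily oxidised. The real difficulty is to set the contiguous C2/C3 pair in absolute and relative terms while joining two different oxygenated arenes in the right orientation (ring A on C3 and O1, ring B on C2). The key step uses the fact that C3a (bonded to C3) and C7a (bonded to O1) are adjacent carbons of ring A, with C7–OMe on the far side of C7a. This is the ortho/ipso pattern of a 2-methoxyaryl iodide whose only free ortho C–H is C3a–H. The O1–C2–C3 unit corresponds to an epoxide whose benzylic carbon keeps its oxygen.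

## Logic of the disconnections

13 to 12 to 11: the O–H bond at C9 is traced back to an O–CH2Ph bond (13 to 12) and the ring B phenol O–H to an O–C(=O)tBu bond (12 to 11). A free primary alcohol would compete for palladium or migrate the epoxide. A free or alkylated para oxygen would make the aryl epoxide ionise at its benzylic carbon. The benzyl ether cannot migrate and the acyl group withdraws electrons. The skeleton is not simplified, but the key step becomes possible. Forward, methanolysis must spare the methyl ester (exchange with methanol is degenerate) and hydrogenolysis must spare the C2–O1 bond.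

11 to 4 + 10: the C3–C3a and O1–C7a bonds are cut. They sit on neighbouring ring A carbons next to the methoxy group, which is what one ortho C–H functionalisation plus one ipso substitution of an aryl iodide produces. The bicyclic core and both stereocentres fall apart into a flat arene and a three-membered ring. Forward, the epoxide must be opened at C3 and not at the benzylic carbon, with inversion, and C–O bond formation at palladium must outrun β-hydride loss. The epoxide must be cis and (2R,3S).

10 to 9: both C–O bonds of the oxirane are cut. A cis-epoxide conjugated to an arene is the product class of chiral dioxirane epoxidation. Both stereocentres of 13 are thereby reduced to one enantioface choice on an achiral alkene. Forward, the alkene must be purely Z and oxygen transfer must be concerted so that the geometry is kept.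

9 to 8 to 6 + 7: the C2=C3 double bond is traced back to a triple bond (9 to 8), then the aryl–C(sp) bond is cut (8 to 6 + 7). The alkyne is the reliable source of Z geometry, and 7 delivers C2, C3 and C9 with the benzyl ether already in place. Ring B shrinks to a bromophenol derivative. Forward, hydrogen uptake must stop at the alkene without touching the benzyl ether, and the coupling must tolerate the aryl ester.

6 to 5: the O–acyl bond is cut. The acyl group is put on first so that every later ring B intermediate is electron-poor and the phenol never interferes with palladium or copper. Forward, this is a simple acylation of a hindered phenol.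

4 to 3 to 2 to 1: C–I is traced back to C–B, C–B to C–OSO2CF3, and that to the phenol O–H. Iodine must sit para to the chain and ortho to the methoxy group, exactly where 1 has its hydroxyl; electrophilic iodination of the deoxygenated arene would go para to the methoxy group instead. The gain is a cheap starting material with all ring A and chain carbons in place. The demand is three interconversions that tolerate the ester, and the cost is that the ring oxygen of 1 is discarded and O1 later comes from 10.

## Other disconnections considered

Alternative 1: The cuts are C2–C1' (the ipso carbon of ring B) and C3–C3a; O1–C2 is left for a later closure.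
- Forward key step: aryllithium A2 would add to boron of the (E)-alkenyl boronate A1 to give ate complex A3. With Pd(OAc)2 and a MandyPhos ligand, the arylpalladium species from ring A bromide A4 would trigger a 1,2-shift of the ring B aryl group from boron to C2 while palladium delivers ring A to C3 on the opposite face, giving acyclic boronate A5.
- In its favour: three achiral pieces are joined in one catalytic, ligand-controlled step, and which carbon receives ring A is not in doubt. A4 would come from 1 in two steps (bromination ortho to the hydroxyl, methoxymethylation) with the phenol oxygen kept as O1. On both points it is better than the chosen plan, which needs three steps to exchange oxygen for iodine.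
- Against it here: a β-substituted alkenyl boronate such as A1 tends to undergo plain Suzuki-type transfer instead of the metallate shift unless boron carries a special diol. A4 is hindered and bromide ion slows this coupling. A2 needs low-temperature lithiation.
- After the key step the C–B bond must be oxidised, the acetal removed and the ring closed at O1–C2. Anti addition to the E-alkene places boron where an invertive displacement would give the cis ring, so closure would have to run through the benzylic cation under thermodynamic control. The C2 centre set by the catalyst is then not used.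
- Comparison: desilylation and hydrogenolysis follow, so four or five steps remain against two. On regiochemical certainty and on precedent for the reaction type alternative 1 is the better. On use of the stereochemistry it creates and on steps after the key step the chosen plan is better. Overall length is about equal.

Alternative 2: The cuts run through ring A itself, C3a–C7a and C6–C7.
- Forward key step: Ph3PAuNTf2 would activate the ynol ether of A6. Furan C2 attacks the oxygen-bearing alkyne carbon (closing the five-membered ring), the terminal alkyne carbon bonds to furan C5, and opening of the arene oxide moves the furan oxygen to C7, giving phenol A7.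
- In its favour: the arene and the dihydrofuran are made in one intramolecular, base-free step, and the mechanism fixes the oxygenation pattern of ring A. On certainty of constitution it is better than the chosen plan.
- Against it here: the step creates no stereocentre, so C2 and C3 must both be built into A6 by a separate asymmetric sequence and the main problem is only moved. A6 is an alkynyl ether of a secondary, electron-rich benzylic alcohol, hard to prepare and apt to ionise under a Lewis-acidic gold catalyst. The 2,4-disubstituted furan is an awkward pattern.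
- Comparison: afterwards the C7 phenol must be methylated, the silyl ether removed, the primary alcohol oxidised to the acid and esterified, and two benzyl ethers removed. That is five or six steps against two. Alternative 2 is stronger only on regiochemistry; on stereocontrol and step economy the chosen plan is clearly ahead.

Alternative 3: The cuts are C2–C3 and O1–C2.
- Forward key step: Cs2CO3 would expel toluenesulfinate from sulfone A8 to give ortho-quinone methide A10. The ylide from sulfonium salt A9 (made with the trans-sulfide; the enantiomer that fits would be chosen) adds at C3, and the phenoxide displaces the sulfide at C2 in a 5-exo-tet closure to give A11.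
- In its favour: (4+1) annulation of quinone methides generated this way with sulfur ylides is a known reaction type, so on precedent it is better than the chosen plan. Ring and both stereocentres form in one step, the trans geometry follows from anti-periplanar closure of the betaine, and the phenol oxygen of 1 is kept. Two steps remain afterwards (desilylation, hydrogenolysis), equal to the chosen plan.
- Against it here: the absolute configuration rests on a stoichiometric chiral sulfide and on facial selectivity in an intermolecular C–C bond formation by a semi-stabilised ylide, where betaine formation can be reversible. A10 carries an alkyl substituent with adjacent C–H bonds and may tautomerise to a vinyl phenol faster than it is trapped. A8 needs an ortho C-alkylation of ring A, and A9 needs several steps.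
- Comparison: total length is about the same. The chosen plan transfers configuration stereospecifically from an epoxide made by catalytic asymmetric oxidation, which is the stronger position on enantiopurity. Alternative 3 is stronger on precedent and equal on the endgame.

Key step: step 8

Remark on the chemistry: benzofuran numbering is used, with C9 for the hydroxymethyl carbon. The target is (2S,3R), trans. The key step keeps the C2–O bond and inverts C3, so the epoxide must be the cis (2R,3S) isomer. The benzylic descriptor changes from R in 10 to S in 11 only because the ranking of its substituents changes.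

Step 1
Reactants: 1 methyl 3-(4-hydroxy-3-methoxyphenyl)propanoate
Product: 2 methyl 3-[3-methoxy-4-(trifluoromethylsulfonyloxy)phenyl]propanoate
Conditions: Tf2O, pyridine, CH2Cl2, 0 °C to rt
Reagents that add atoms: trifluoromethanesulfonic anhydride, O=S(=O)(OS(=O)(=O)C(F)(F)F)C(F)(F)F
Why: O-sulfonylation of the phenol turns the C4–O bond into a leaving group for palladium; the methyl ester is inert to Tf2O and pyridine.

Step 2
Reactants: 2 methyl 3-[3-methoxy-4-(trifluoromethylsulfonyloxy)phenyl]propanoate
Product: 3 methyl 3-[3-methoxy-4-(4,4,5,5-tetramethyl-1,3,2-dioxaborolan-2-yl)phenyl]propanoate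
Conditions: B2pin2, PdCl2(dppf) (3 mol%), KOAc, 1,4-dioxane, 90 °C
Reagents that add atoms: bis(pinacolato)diboron, CC1(C)OB(OC1(C)C)B1OC(C)(C)C(C)(C)O1
Why: Miyaura borylation, by oxidative addition of the aryl triflate to zerovalent palladium, acetate-assisted transmetalation and reductive elimination; KOAc is too weak to hydrolyse the ester or to start Suzuki homocoupling.

Step 3
Reactants: 3 methyl 3-[3-methoxy-4-(4,4,5,5-tetramethyl-1,3,2-dioxaborolan-2-yl)phenyl]propanoate
Product: 4 methyl 3-(4-iodo-3-methoxyphenyl)propanoate
Conditions: CuI (10 mol%), 1,10-phenanthroline (20 mol%), KI (1.5 equiv), MeOH/H2O 4:1, air, 80 °C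
Reagents that add atoms: potassium iodide, [K+].[I-]
Why: Copper-mediated iododeboronation: the aryl group passes from boron to copper and C–I bond formation under air puts iodine exactly on the ipso carbon, whereas an electrophilic iodinating agent could also attack the C–H para to the methoxy group. Methanol as solvent makes ester exchange degenerate.

Step 4
Reactants: 5 4-bromo-2,6-dimethoxyphenol
Product: 6 4-bromo-2,6-dimethoxyphenyl pivalate
Conditions: PivCl, Et3N, DMAP (cat.), CH2Cl2, 0 °C to rt
Reagents that add atoms: pivaloyl chloride, CC(C)(C)C(=O)Cl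
Why: DMAP-catalysed acylation of the phenol. The pivalate lowers the electron density of ring B, so the later aryl epoxide does not ionise at its benzylic carbon, and it is hindered enough to survive amines and carbonate.

Step 5
Reactants: 6 4-bromo-2,6-dimethoxyphenyl pivalate; 7 benzyl propargyl ether
Product: 8 4-[3-(benzyloxy)prop-1-yn-1-yl]-2,6-dimethoxyphenyl pivalate
Conditions: PdCl2(PPh3)2 (3 mol%), CuI (5 mol%), Et3N/DMF, 70 °C
Reagents that add atoms: none
Why: Sonogashira coupling of the aryl bromide with the terminal alkyne; the para acyloxy and meta methoxy groups leave the C–Br bond reactive enough, and the tertiary amine cannot attack the hindered ester.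

Step 6
Reactants: 8 4-[3-(benzyloxy)prop-1-yn-1-yl]-2,6-dimethoxyphenyl pivalate
Product: 9 4-[(1Z)-3-(benzyloxy)prop-1-en-1-yl]-2,6-dimethoxyphenyl pivalate
Conditions: H2 (1 atm), Pd/CaCO3 poisoned with Pb(OAc)2, quinoline, EtOAc, rt
Reagents that add atoms: none
Why: Lindlar semihydrogenation: syn delivery of hydrogen on the poisoned palladium surface should give the Z-alkene and stop there; this catalyst does not hydrogenolyse the benzyl ether or the aryl ester.

Step 7
Reactants: 9 4-[(1Z)-3-(benzyloxy)prop-1-en-1-yl]-2,6-dimethoxyphenyl pivalate
Product: 10 4-[(2R,3S)-3-(benzyloxymethyl)oxiran-2-yl]-2,6-dimethoxyphenyl pivalate (cis)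
Conditions: D-glucose-derived spiro-oxazolidinone ketone (N-4-tolyl, 25 mol%), KHSO5 (as 2KHSO5·KHSO4·K2SO4), K2CO3, Bu4NHSO4 (cat.), DME/dimethoxymethane–aq. buffer (pH about 8), −10 °C
Reagents that add atoms: potassium peroxymonosulfate, [K+].[O-]S(=O)(=O)OO
Why: Shi epoxidation with the ketone type designed for cis-alkenes conjugated to an arene: the chiral dioxirane transfers oxygen in a concerted spiro transition state, so the Z geometry is carried into the cis-epoxide. The aryl group lies next to the oxazolidinone, which by analogy with cis-β-methylstyrene should give R at the benzylic carbon and S at C3. The buffered, cold medium spares the pivalate and the epoxide.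

Step 8
Reactants: 4 methyl 3-(4-iodo-3-methoxyphenyl)propanoate; 10 4-[(2R,3S)-3-(benzyloxymethyl)oxiran-2-yl]-2,6-dimethoxyphenyl pivalate
Product: 11 methyl 3-[(2S,3R)-3-(benzyloxymethyl)-2-[3,5-dimethoxy-4-(pivaloyloxy)phenyl]-7-methoxy-2,3-dihydro-1-benzofuran-5-yl]propanoate
Conditions: Pd(OAc)2 (10 mol%), XPhos (20 mol%), norbornene (1 equiv), K2CO3 (2 equiv), NMP, 80 °C, N2; 4 in 1.5-fold excess
Reagents that add atoms: none
Why: Proposed new method: zerovalent palladium inserts into the C–I bond of 4, and norbornene insertion with palladation of the only free ortho C–H gives an aryl–norbornyl palladacycle of divalent palladium, which should open 10 by backside attack at C3 (the carbon bearing the benzyloxymethyl group) to give a tetravalent palladium alkyl whose reductive elimination forms C3–C3a; β-carbon elimination then expels norbornene and C–O reductive elimination of the C2 alkoxide at the ipso carbon forms O1–C7a. The closest known reaction type is the palladium/norbornene (Catellani) annulation of aryl iodides with terminal epoxides to 2-substituted 2,3-dihydrobenzofurans; a cis-2,3-disubstituted aryl epoxide has not been used in it. The dihydrofuran ring is closed in a (3+2) sense, the last bond (O1–C7a) by reductive elimination from a six-membered aryl(alkoxo)palladium chelate. C3 is the one new stereocentre and is substrate-controlled: inversion at the S-configured epoxide carbon followed by retentive C–C reductive elimination gives 3R, while C2 keeps its C–O bond and its spatial arrangement, so the cis-epoxide maps onto the trans ring. The step needs opening at the non-benzylic carbon, which the steric demand of the palladacycle against the aryl-bearing carbon and the electron-poor pivaloyloxy ring (little benzylic cation character) are meant to secure. It also needs a single ortho alkylation, which the C7 methoxy group ensures by blocking the other ortho position and forcing norbornene extrusion. The methyl ester, aryl pivalate and benzyl ether should be inert to anhydrous carbonate and to palladium under these conditions.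

Step 9
Reactants: 11 methyl 3-[(2S,3R)-3-(benzyloxymethyl)-2-[3,5-dimethoxy-4-(pivaloyloxy)phenyl]-7-methoxy-2,3-dihydro-1-benzofuran-5-yl]propanoate
Product: 12 methyl 3-[(2S,3R)-3-(benzyloxymethyl)-2-(4-hydroxy-3,5-dimethoxyphenyl)-7-methoxy-2,3-dihydro-1-benzofuran-5-yl]propanoate
Conditions: K2CO3 (1.5 equiv), MeOH, rt
Reagents that add atoms: none
Why: Base-catalysed methanolysis (transesterification) of the aryl pivalate; the phenoxide leaving group makes it far more labile than an alkyl ester, and the methyl ester can only exchange into itself. No stereocentre is touched at room temperature.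

Step 10
Reactants: 12 methyl 3-[(2S,3R)-3-(benzyloxymethyl)-2-(4-hydroxy-3,5-dimethoxyphenyl)-7-methoxy-2,3-dihydro-1-benzofuran-5-yl]propanoate
Product: 13 methyl 3-[(2S,3R)-2-(4-hydroxy-3,5-dimethoxyphenyl)-3-(hydroxymethyl)-7-methoxy-2,3-dihydro-1-benzofuran-5-yl]propanoate
Conditions: H2 (1 atm), Pd/C (10 wt%), EtOAc, rt, stopped at full conversion
Reagents that add atoms: none
Why: Catalytic hydrogenolysis of the primary benzyl ether. The ring C2–O1 bond is a secondary, hindered benzylic ether and should be cleaved much more slowly, and the stereocentres are not involved.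

Compound list
1 | methyl 3-(4-hydroxy-3-methoxyphenyl)propanoate | COC(=O)CCc1ccc(O)c(OC)c1 | starting material
2 | methyl 3-[3-methoxy-4-(trifluoromethylsulfonyloxy)phenyl]propanoate | COC(=O)CCc1ccc(OS(=O)(=O)C(F)(F)F)c(OC)c1 | intermediate
3 | methyl 3-[3-methoxy-4-(4,4,5,5-tetramethyl-1,3,2-dioxaborolan-2-yl)phenyl]propanoate | COC(=O)CCc1ccc(B2OC(C)(C)C(C)(C)O2)c(OC)c1 | intermediate
4 | methyl 3-(4-iodo-3-methoxyphenyl)propanoate | COC(=O)CCc1ccc(I)c(OC)c1 | intermediate
5 | 4-bromo-2,6-dimethoxyphenol | COc1cc(Br)cc(OC)c1O | starting material
6 | 4-bromo-2,6-dimethoxyphenyl pivalate | COc1cc(Br)cc(OC)c1OC(=O)C(C)(C)C | intermediate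
7 | benzyl propargyl ether | C#CCOCc1ccccc1 | starting material
8 | 4-[3-(benzyloxy)prop-1-yn-1-yl]-2,6-dimethoxyphenyl pivalate | COc1cc(C#CCOCc2ccccc2)cc(OC)c1OC(=O)C(C)(C)C | intermediate
9 | 4-[(1Z)-3-(benzyloxy)prop-1-en-1-yl]-2,6-dimethoxyphenyl pivalate | COc1cc(/C=C\COCc2ccccc2)cc(OC)c1OC(=O)C(C)(C)C | intermediate
10 | 4-[(2R,3S)-3-(benzyloxymethyl)oxiran-2-yl]-2,6-dimethoxyphenyl pivalate | O1[C@@H](COCc2ccccc2)[C@H]1c1cc(OC)c(OC(=O)C(C)(C)C)c(OC)c1 | intermediate
11 | methyl 3-[(2S,3R)-3-(benzyloxymethyl)-2-[3,5-dimethoxy-4-(pivaloyloxy)phenyl]-7-methoxy-2,3-dihydro-1-benzofuran-5-yl]propanoate | COC(=O)CCc1cc(OC)c2c(c1)[C@H](COCc1ccccc1)[C@@H](c1cc(OC)c(OC(=O)C(C)(C)C)c(OC)c1)O2 | intermediate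
12 | methyl 3-[(2S,3R)-3-(benzyloxymethyl)-2-(4-hydroxy-3,5-dimethoxyphenyl)-7-methoxy-2,3-dihydro-1-benzofuran-5-yl]propanoate | COC(=O)CCc1cc(OC)c2c(c1)[C@H](COCc1ccccc1)[C@@H](c1cc(OC)c(O)c(OC)c1)O2 | intermediate
13 | methyl 3-[(2S,3R)-2-(4-hydroxy-3,5-dimethoxyphenyl)-3-(hydroxymethyl)-7-methoxy-2,3-dihydro-1-benzofuran-5-yl]propanoate | COC(=O)CCc1cc(OC)c2c(c1)[C@H](CO)[C@@H](c1cc(OC)c(O)c(OC)c1)O2 | target

Total step count: 10 (three to 4, four to 10, the key step, two after it). Longest linear sequence: 7 steps (5 to 13 through steps 4 to 10).

Least certain steps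

Step 8 (key step, proposed new method). The most likely failures are opening of the epoxide at its benzylic carbon, or no opening at all. Both epoxide carbons are secondary, the benzylic one is electronically activated, and the benzyloxymethyl group inductively deactivates C3. Loss of a β-hydride from the palladium alkoxide before C–O bond formation and isomerisation of the epoxide to a ketone are further risks.

The fallback uses known chemistry, sets out from 1 and 8 and comes back at 12. It keeps the phenol oxygen of 1 as O1 and closes the ring at O1–C2.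
- Iodination of 1 ortho to the hydroxyl group (N-iodosuccinimide, cat. TsOH, MeCN) should give methyl 3-(4-hydroxy-3-iodo-5-methoxyphenyl)propanoate F1.
- Copper-catalysed borylation–protonation of 8 (CuCl, Xantphos, NaOtBu cat., B2pin2, MeOH, THF) should give 4-[(1Z)-3-(benzyloxy)-2-(4,4,5,5-tetramethyl-1,3,2-dioxaborolan-2-yl)prop-1-en-1-yl]-2,6-dimethoxyphenyl pivalate F2, with boron on the alkyne carbon remote from the arene.
- Suzuki coupling of F1 with F2 (PdCl2(dppf), K3PO4, dioxane/H2O, 80 °C) should give methyl 3-{3-[(Z)-3-(benzyloxy)-1-[3,5-dimethoxy-4-(pivaloyloxy)phenyl]prop-1-en-2-yl]-4-hydroxy-5-methoxyphenyl}propanoate F3.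
- Asymmetric hydrogenation with a cationic iridium phosphine–oxazoline complex ([Ir(cod)(tBu-PHOX)]BArF, H2 50 bar, CH2Cl2), the catalyst class developed for α-substituted stilbenes, should set C3 in methyl 3-{3-[(2R)-1-(benzyloxy)-3-[3,5-dimethoxy-4-(pivaloyloxy)phenyl]propan-2-yl]-4-hydroxy-5-methoxyphenyl}propanoate F4. The ligand enantiomer is chosen for this sense.
- Methanolysis (K2CO3, MeOH) should give methyl 3-{3-[(2R)-1-(benzyloxy)-3-(4-hydroxy-3,5-dimethoxyphenyl)propan-2-yl]-4-hydroxy-5-methoxyphenyl}propanoate F5.
- Ag2O in CH2Cl2 should oxidise the more electron-rich ring B phenol to methyl 3-{3-[(2R)-1-(benzyloxy)-3-(3,5-dimethoxy-4-oxocyclohexa-2,5-dien-1-ylidene)propan-2-yl]-4-hydroxy-5-methoxyphenyl}propanoate F6. The ring A phenol captures this quinone methide in a 5-exo closure anti to the C3 substituent, the ring-forming event of biomimetic phenylcoumaran synthesis, to give 12.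

Step 7. The risks are insufficient enantioface discrimination on a cis-alkene that carries a polar allylic ether, and acid-promoted opening of the aryl epoxide during isolation.

The fallback sets out from 6 and comes back at 10. It relies on reagent control with a firmly predictable sense.
- Sonogashira coupling of 6 with propargyl alcohol (PdCl2(PPh3)2, CuI, Et3N) should give 4-(3-hydroxyprop-1-yn-1-yl)-2,6-dimethoxyphenyl pivalate F7.
- Lindlar semihydrogenation should give 4-[(1Z)-3-hydroxyprop-1-en-1-yl]-2,6-dimethoxyphenyl pivalate F8.
- Sharpless asymmetric epoxidation (Ti(OiPr)4, L-(+)-diethyl tartrate, tBuOOH, 4 Å sieves, CH2Cl2, −20 °C) should give 4-[(2R,3S)-3-(hydroxymethyl)oxiran-2-yl]-2,6-dimethoxyphenyl pivalate F9.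
- Benzylation under neutral conditions (BnBr, Ag2O, CH2Cl2), which avoids alkoxide-induced epoxide migration and acyl transfer, returns to 10.

Step 10. The risk is reductive cleavage of the benzylic C2–O1 bond alongside the slow hydrogenolysis of an aliphatic benzyl ether, made easier by the free para phenol.

The fallback sets out from 11 and comes back at 13, with the order of deprotection reversed. Hydrogenolysis is run on 11 while ring B is still the electron-poor pivalate (H2, Pd/C, EtOAc) to give methyl 3-[(2S,3R)-2-[3,5-dimethoxy-4-(pivaloyloxy)phenyl]-3-(hydroxymethyl)-7-methoxy-2,3-dihydro-1-benzofuran-5-yl]propanoate F10. Methanolysis (K2CO3, MeOH) then gives 13.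

Step 3. The risks are protodeboronation of the electron-rich aryl boronate and partial ester hydrolysis in the warm aqueous medium.

The fallback sets out from 2 and comes back at 4 without boron.
- Buchwald–Hartwig coupling of 2 with benzophenone imine (Pd(OAc)2, BINAP, Cs2CO3, toluene, 100 °C) should give methyl 3-{4-[(diphenylmethylidene)amino]-3-methoxyphenyl}propanoate F11.
- Mild acid hydrolysis (aq. HCl, THF) should give methyl 3-(4-amino-3-methoxyphenyl)propanoate F12.
- Diazotisation (NaNO2, TsOH, MeCN/H2O) should give 2-methoxy-4-(3-methoxy-3-oxopropyl)benzenediazonium tosylate F13, which KI converts to 4 in a Sandmeyer-type iodination.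

Further compounds
F1 | step 8 | methyl 3-(4-hydroxy-3-iodo-5-methoxyphenyl)propanoate | COC(=O)CCc1cc(I)c(O)c(OC)c1
F2 | step 8 | 4-[(1Z)-3-(benzyloxy)-2-(4,4,5,5-tetramethyl-1,3,2-dioxaborolan-2-yl)prop-1-en-1-yl]-2,6-dimethoxyphenyl pivalate | COc1cc(/C=C(\COCc2ccccc2)B2OC(C)(C)C(C)(C)O2)cc(OC)c1OC(=O)C(C)(C)C
F3 | step 8 | methyl 3-{3-[(Z)-3-(benzyloxy)-1-[3,5-dimethoxy-4-(pivaloyloxy)phenyl]prop-1-en-2-yl]-4-hydroxy-5-methoxyphenyl}propanoate | COC(=O)CCc1cc(OC)c(O)c(c1)/C(COCc1ccccc1)=C/c1cc(OC)c(OC(=O)C(C)(C)C)c(OC)c1
F4 | step 8 | methyl 3-{3-[(2R)-1-(benzyloxy)-3-[3,5-dimethoxy-4-(pivaloyloxy)phenyl]propan-2-yl]-4-hydroxy-5-methoxyphenyl}propanoate | COC(=O)CCc1cc(OC)c(O)c(c1)[C@H](COCc1ccccc1)Cc1cc(OC)c(OC(=O)C(C)(C)C)c(OC)c1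
F5 | step 8 | methyl 3-{3-[(2R)-1-(benzyloxy)-3-(4-hydroxy-3,5-dimethoxyphenyl)propan-2-yl]-4-hydroxy-5-methoxyphenyl}propanoate | COC(=O)CCc1cc(OC)c(O)c(c1)[C@H](COCc1ccccc1)Cc1cc(OC)c(O)c(OC)c1
F6 | step 8 | methyl 3-{3-[(2R)-1-(benzyloxy)-3-(3,5-dimethoxy-4-oxocyclohexa-2,5-dien-1-ylidene)propan-2-yl]-4-hydroxy-5-methoxyphenyl}propanoate | COC(=O)CCc1cc(OC)c(O)c(c1)[C@H](COCc1ccccc1)C=C1C=C(OC)C(=O)C(OC)=C1
F7 | step 7 | 4-(3-hydroxyprop-1-yn-1-yl)-2,6-dimethoxyphenyl pivalate | COc1cc(C#CCO)cc(OC)c1OC(=O)C(C)(C)C
F8 | step 7 | 4-[(1Z)-3-hydroxyprop-1-en-1-yl]-2,6-dimethoxyphenyl pivalate | COc1cc(/C=C\CO)cc(OC)c1OC(=O)C(C)(C)C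
F9 | step 7 | 4-[(2R,3S)-3-(hydroxymethyl)oxiran-2-yl]-2,6-dimethoxyphenyl pivalate | O1[C@@H](CO)[C@H]1c1cc(OC)c(OC(=O)C(C)(C)C)c(OC)c1
F10 | step 10 | methyl 3-[(2S,3R)-2-[3,5-dimethoxy-4-(pivaloyloxy)phenyl]-3-(hydroxymethyl)-7-methoxy-2,3-dihydro-1-benzofuran-5-yl]propanoate | COC(=O)CCc1cc(OC)c2c(c1)[C@H](CO)[C@@H](c1cc(OC)c(OC(=O)C(C)(C)C)c(OC)c1)O2
F11 | step 3 | methyl 3-{4-[(diphenylmethylidene)amino]-3-methoxyphenyl}propanoate | COC(=O)CCc1ccc(N=C(c2ccccc2)c2ccccc2)c(OC)c1
F12 | step 3 | methyl 3-(4-amino-3-methoxyphenyl)propanoate | COC(=O)CCc1ccc(N)c(OC)c1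
F13 | step 3 | 2-methoxy-4-(3-methoxy-3-oxopropyl)benzenediazonium 4-methylbenzenesulfonate | COC(=O)CCc1ccc([N+]#N)c(OC)c1.Cc1ccc(cc1)S(=O)(=O)[O-]
A1 | alternative 1 | tert-butyldimethyl{[(2E)-3-(4,4,5,5-tetramethyl-1,3,2-dioxaborolan-2-yl)prop-2-en-1-yl]oxy}silane | CC(C)(C)[Si](C)(C)OC/C=C/B1OC(C)(C)C(C)(C)O1
A2 | alternative 1 | (4-benzyloxy-3,5-dimethoxyphenyl)lithium | [Li]c1cc(OC)c(OCc2ccccc2)c(OC)c1
A3 | alternative 1 | lithium (4-benzyloxy-3,5-dimethoxyphenyl)[(1E)-3-(tert-butyldimethylsilyloxy)prop-1-en-1-yl](pinacolato)borate | [Li+].CC(C)(C)[Si](C)(C)OC/C=C/[B-]1(c2cc(OC)c(OCc3ccccc3)c(OC)c2)OC(C)(C)C(C)(C)O1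
A4 | alternative 1 | methyl 3-[3-bromo-5-methoxy-4-(methoxymethoxy)phenyl]propanoate | COC(=O)CCc1cc(Br)c(OCOC)c(OC)c1
A5 | alternative 1 | methyl 3-{3-[(2R,3S)-3-(4-benzyloxy-3,5-dimethoxyphenyl)-1-(tert-butyldimethylsilyloxy)-3-(4,4,5,5-tetramethyl-1,3,2-dioxaborolan-2-yl)propan-2-yl]-5-methoxy-4-(methoxymethoxy)phenyl}propanoate | COC(=O)CCc1cc(OC)c(OCOC)c(c1)[C@H](CO[Si](C)(C)C(C)(C)C)[C@@H](c1cc(OC)c(OCc2ccccc2)c(OC)c1)B1OC(C)(C)C(C)(C)O1
A6 | alternative 2 | tert-butyl{3-[5-[(1S,2R)-3-(benzyloxy)-1-(4-benzyloxy-3,5-dimethoxyphenyl)-1-(ethynyloxy)propan-2-yl]furan-3-yl]propoxy}dimethylsilane | CC(C)(C)[Si](C)(C)OCCCc1coc(c1)[C@H](COCc1ccccc1)[C@@H](c1cc(OC)c(OCc2ccccc2)c(OC)c1)OC#C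
A7 | alternative 2 | (2S,3R)-2-(4-benzyloxy-3,5-dimethoxyphenyl)-3-(benzyloxymethyl)-5-[3-(tert-butyldimethylsilyloxy)propyl]-2,3-dihydro-1-benzofuran-7-ol | CC(C)(C)[Si](C)(C)OCCCc1cc(O)c2c(c1)[C@H](COCc1ccccc1)[C@@H](c1cc(OC)c(OCc3ccccc3)c(OC)c1)O2
A8 | alternative 3 | methyl 3-{3-[2-(tert-butyldimethylsilyloxy)-1-(4-methylphenylsulfonyl)ethyl]-4-hydroxy-5-methoxyphenyl}propanoate (racemic) | COC(=O)CCc1cc(OC)c(O)c(c1)C(CO[Si](C)(C)C(C)(C)C)S(=O)(=O)c1ccc(C)cc1
A9 | alternative 3 | trans-1-(4-benzyloxy-3,5-dimethoxybenzyl)-2,5-dimethylthiolan-1-ium tetrafluoroborate (one enantiomer; configuration not encoded in the SMILES) | CC1CCC(C)[S+]1Cc1cc(OC)c(OCc2ccccc2)c(OC)c1.F[B-](F)(F)F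
A10 | alternative 3 | methyl 3-{5-[2-(tert-butyldimethylsilyloxy)ethylidene]-3-methoxy-4-oxocyclohexa-1,2-dien-1-yl}propanoate (ortho-quinone methide: 6-alkylidenecyclohexa-2,4-dienone form) | COC(=O)CCC1=CC(=CCO[Si](C)(C)C(C)(C)C)C(=O)C(OC)=C1
A11 | alternative 3 | methyl 3-[(2S,3R)-2-(4-benzyloxy-3,5-dimethoxyphenyl)-3-[(tert-butyldimethylsilyloxy)methyl]-7-methoxy-2,3-dihydro-1-benzofuran-5-yl]propanoate | COC(=O)CCc1cc(OC)c2c(c1)[C@H](CO[Si](C)(C)C(C)(C)C)[C@@H](c1cc(OC)c(OCc3ccccc3)c(OC)c1)O2
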